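**Strategy.** Lobatin B is disconnected at C2–C3 of the ten-membered carbocycle. The C1 ketone, C2 and the C3 enol-ether carbon of the 3(2H)-furanone ring form a 1,3-dioxygenated unit inside that carbocycle, which is the retron of a 4,5-dihydroisoxazole spanning C1–C3. An intramolecular nitrile oxide–alkene cycloaddition between a C3 nitrile oxide and the C1=C2 vinyl group on the C10 carbinol forms C2–C3 and C1–O, closing the isoxazoline and the carbocycle in one operation and masking the furanone. The precursor is an open-chain trans-γ-lactone carrying the (Z)-C3 enal oxime on C6, the C8 isovalerate/C9 PMB ether/C10 vinyl carbinol chain on C7, and the methylene lactone masked as its dimethylamine adduct.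

Key step: step 19

**Remarks on the chemistry (made before the steps)**
- Germacrane numbering is used: C1 ketone, C2=C3 enol ether, C4=C5, C6 lactone carbinol, C7, C8 ester carbinol, C9 carbinol, C10 quaternary, C11–C13 methylene lactone. PMB = 4-methoxybenzyl, TES = triethylsilyl, TBDPS = tert-butyldiphenylsilyl, pin = pinacolato.
- Structure check: the target is (4Z,6R,7S,8S,9R,10R) with a 6,7-trans lactone. The threo C8/C9 diol maps onto L-tartrate (tartrate C1→C10, C2→C9, C3→C8, C4→C7). No stereodescriptor of the target needed correction.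
- The butenolide used is 4-methyl-2(5H)-furanone. Its carbonyl carbon becomes the C6 aldehyde and its CH2O carbon becomes C3; the 3-methyl isomer would interchange these termini.
- At C10 the methyl group must be added last (vinyl ketone + MeMgBr, chelation control). Vinyl Grignard addition to the methyl ketone under the same control would give the C10 epimer.
- Metal-mediated additions of 2-(bromomethyl)alk-2-enoates to aldehydes are intrinsically syn and would give the cis-lactone. The trans-lactone is therefore made from an allylboronate with C8 cis to the ester.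
- Precursor design: O9 is carried as a PMB ether, which lets O8 be acylated selectively, keeps O9 from competing in furanone formation, and falls in the same acid step. The amine mask is added only after the oxime exists, and the amine is protonated during oxime chlorination.
- C1, C11 and the oxime geometry are transient; one isomer is drawn. C11 is drawn with CH2NMe2 trans to C8.

**Route**

Step 1
Reactants: 1 diethyl L-tartrate
Product: 3 diethyl (2R,3R)-2-hydroxy-3-[(4-methoxybenzyl)oxy]butanedioate, via stannylene acetal 2 (not isolated)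
Conditions: Bu2SnO, toluene, reflux (Dean–Stark); then PMBCl, CsF, DMF, rt
Reagents that add atoms: 4-methoxybenzyl chloride, COc1ccc(CCl)cc1
Why: Stannylene-acetal-mediated mono-O-alkylation of the C2-symmetric diol gives a single ether and makes the two ends of the tartrate different without touching a stereocentre.

Step 2
Reactants: 3 diethyl (2R,3R)-2-hydroxy-3-[(4-methoxybenzyl)oxy]butanedioate
Product: 4 ethyl (2R,3S)-3,4-dihydroxy-2-[(4-methoxybenzyl)oxy]butanoate
Conditions: BH3·SMe2, NaBH4 (5 mol%), THF, 0 °C → rt; MeOH quench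
Reagents that add atoms: none
Why: Hydroxyl-directed borane reduction delivers hydride only to the ester next to the free hydroxyl (future C7), so the ester next to the PMB ether (future C10) survives.

Step 3
Reactants: 4 ethyl (2R,3S)-3,4-dihydroxy-2-[(4-methoxybenzyl)oxy]butanoate
Product: 5 ethyl (2R,3S)-2-[(4-methoxybenzyl)oxy]-3,4-bis(triethylsilyloxy)butanoate
Conditions: TESCl, imidazole, DMAP (cat.), CH2Cl2, 0 °C → rt
Reagents that add atoms: chlorotriethylsilane, CC[Si](Cl)(CC)CC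
Why: Standard silyl ether formation at the primary and secondary hydroxyls, which also blocks lactonisation of the 4-hydroxy ester.

Step 4
Reactants: 5 ethyl (2R,3S)-2-[(4-methoxybenzyl)oxy]-3,4-bis(triethylsilyloxy)butanoate
Product: 7 (4R,5S)-4-[(4-methoxybenzyl)oxy]-5,6-bis(triethylsilyloxy)hex-1-en-3-one, via Weinreb amide 6 (not isolated)
Conditions: MeNH(OMe)·HCl, i-PrMgCl, THF, −20 °C; then CH2=CHMgBr, −20 → 0 °C; inverse quench into cold aq. NaHSO4
Reagents that add atoms: vinylmagnesium bromide, C=C[Mg]Br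
Why: One-flask Weinreb ketone synthesis, in which the chelated tetrahedral adduct of the amide and the vinyl Grignard reagent collapses to the enone only on acidic quench, which also keeps the released amine from adding to the enone.

Step 5
Reactants: 7 (4R,5S)-4-[(4-methoxybenzyl)oxy]-5,6-bis(triethylsilyloxy)hex-1-en-3-one
Product: 8 (3S,4R,5S)-4-[(4-methoxybenzyl)oxy]-3-methyl-5,6-bis(triethylsilyloxy)hex-1-en-3-ol
Conditions: MeMgBr, THF, −78 °C; aq. NH4Cl
Reagents that add atoms: methylmagnesium bromide, C[Mg]Br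
Why: Chelation-controlled Grignard 1,2-addition, in which magnesium bridges the C10 carbonyl and the C9 PMB ether oxygen and methyl attacks the face syn to the C9 hydrogen (anti to C8), setting C10 as in the target; the hard reagent and the chelated carbonyl favour 1,2- over 1,4-addition.

Step 6
Reactants: 8 (3S,4R,5S)-4-[(4-methoxybenzyl)oxy]-3-methyl-5,6-bis(triethylsilyloxy)hex-1-en-3-ol
Product: 9 (3S,4R,5S)-4-[(4-methoxybenzyl)oxy]-3-methyl-3,5,6-tris(triethylsilyloxy)hex-1-ene
Conditions: TESOTf, 2,6-lutidine, CH2Cl2, −78 → 0 °C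
Reagents that add atoms: triethylsilyl trifluoromethanesulfonate, CC[Si](CC)(CC)OS(=O)(=O)C(F)(F)F
Why: Silyl triflate protection of the hindered tertiary allylic alcohol keeps it out of the activated-sulfoxide oxidation of step 7 and the acetylide acylation of step 9.

Step 7
Reactants: 9 (3S,4R,5S)-4-[(4-methoxybenzyl)oxy]-3-methyl-3,5,6-tris(triethylsilyloxy)hex-1-ene
Product: 10 (2R,3R,4S)-3-[(4-methoxybenzyl)oxy]-4-methyl-2,4-bis(triethylsilyloxy)hex-5-enal
Conditions: (COCl)2, DMSO, CH2Cl2, −78 → −30 °C; Et3N, −78 °C → rt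
Reagents that add atoms: none
Why: Swern oxidation applied directly to the primary triethylsilyl ether, which is cleaved and oxidised in place while the secondary and tertiary silyl ethers remain.

Step 8
Reactants: 10 (2R,3R,4S)-3-[(4-methoxybenzyl)oxy]-4-methyl-2,4-bis(triethylsilyloxy)hex-5-enal
Product: 11 (3S,4R,5S)-4-[(4-methoxybenzyl)oxy]-3-methyl-3,5-bis(triethylsilyloxy)hept-1-en-6-yne
Conditions: dimethyl (1-diazo-2-oxopropyl)phosphonate, K2CO3, MeOH, 0 °C → rt
Reagents that add atoms: dimethyl (1-diazo-2-oxopropyl)phosphonate, COP(=O)(OC)C(=[N+]=[N-])C(C)=O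
Why: Ohira–Bestmann homologation turns the C7 aldehyde into an alkyne and adds C11 under carbonate base mild enough to leave the α-silyloxy centre C8 intact.

Step 9
Reactants: 11 (3S,4R,5S)-4-[(4-methoxybenzyl)oxy]-3-methyl-3,5-bis(triethylsilyloxy)hept-1-en-6-yne
Product: 13 methyl (4S,5R,6S)-5-[(4-methoxybenzyl)oxy]-6-methyl-4,6-bis(triethylsilyloxy)oct-7-en-2-ynoate, via lithium acetylide 12 (not isolated)
Conditions: n-BuLi, THF, −78 °C; ClCO2Me, −78 → 0 °C
Reagents that add atoms: methyl chloroformate, COC(=O)Cl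
Why: Deprotonation of the terminal alkyne and C-acylation of the acetylide with the chloroformate installs C12 as the methyl alkynoate.

Step 10
Reactants: 13 methyl (4S,5R,6S)-5-[(4-methoxybenzyl)oxy]-6-methyl-4,6-bis(triethylsilyloxy)oct-7-en-2-ynoate
Product: 15 methyl (2Z,4S,5R,6S)-5-[(4-methoxybenzyl)oxy]-6-methyl-2-[(4,4,5,5-tetramethyl-1,3,2-dioxaborolan-2-yl)methyl]-4,6-bis(triethylsilyloxy)octa-2,7-dienoate, via vinylalane 14 (not isolated)
Conditions: i-Bu2AlH, HMPA, MeCu (10 mol%, from MeLi and CuI), THF, −50 → −20 °C; then ICH2B(pin), −20 °C → rt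
Reagents that add atoms: 2-(iodomethyl)-4,4,5,5-tetramethyl-1,3,2-dioxaborolane, CC1(C)OB(CI)OC1(C)C
Why: Copper-catalysed conjugate hydroalumination of the alkynoate followed by α-alkylation with the iodomethylboronate places hydrogen at C7 and the CH2B group at C11 on the same side, so C8 ends cis to the ester and trans to CH2B, the geometry required for the trans-lactone.

Step 11
Reactants: 16 4-methyl-2(5H)-furanone
Product: 18 (2Z)-4-(tert-butyldiphenylsilyloxy)-N-methoxy-N,3-dimethylbut-2-enamide, via hydroxy amide 17 (not isolated)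
Conditions: MeNH(OMe)·HCl, AlMe3, CH2Cl2, 0 °C → rt; work-up; crude, TBDPSCl, imidazole, CH2Cl2, 0 °C
Reagents that add atoms: N,O-dimethylhydroxylamine hydrochloride, CNOC.Cl; tert-butyl(chloro)diphenylsilane, CC(C)(C)[Si](Cl)(c1ccccc1)c1ccccc1
Why: Aluminium amide aminolysis opens the butenolide to the (Z)-hydroxy Weinreb amide with the ring-imposed alkene geometry, and immediate silylation prevents relactonisation.

Step 12
Reactants: 18 (2Z)-4-(tert-butyldiphenylsilyloxy)-N-methoxy-N,3-dimethylbut-2-enamide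
Product: 19 (2Z)-4-(tert-butyldiphenylsilyloxy)-3-methylbut-2-enal
Conditions: i-Bu2AlH, THF, −78 °C; aq. Rochelle salt
Reagents that add atoms: none
Why: Weinreb amide reduction stops at the aldehyde through the chelated aluminium hemiaminal, and the low temperature and non-acidic work-up preserve the Z geometry.

Step 13
Reactants: 15 methyl (2Z,4S,5R,6S)-5-[(4-methoxybenzyl)oxy]-6-methyl-2-[(pinacolboryl)methyl]-4,6-bis(triethylsilyloxy)octa-2,7-dienoate; 19 (2Z)-4-(tert-butyldiphenylsilyloxy)-3-methylbut-2-enal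
Product: 21 (4S,5R)-5-[(1Z)-3-(tert-butyldiphenylsilyloxy)-2-methylprop-1-en-1-yl]-4-[(1S,2R,3S)-2-[(4-methoxybenzyl)oxy]-3-methyl-1,3-bis(triethylsilyloxy)pent-4-en-1-yl]-3-methylideneoxolan-2-one, via borate ester 20 (not isolated)
Conditions: toluene, 4 Å MS, 70 °C; then PPTS (cat.), CH2Cl2, rt
Reagents that add atoms: none
Why: Thermal allylboration through a closed six-membered chair transition state followed by lactonisation of the borate onto the methyl ester: with C8 trans to CH2B and the aldehyde substituent equatorial the addition is anti, which gives the 6,7-trans lactone, and the aldehyde adds to the C7 face opposite the bulky C9 branch of the allylic C8 centre (C8–H eclipsing the alkene to avoid allylic strain), which sets C7 and with it C6.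

Step 14
Reactants: 21 (4S,5R)-5-[(1Z)-3-(tert-butyldiphenylsilyloxy)-2-methylprop-1-en-1-yl]-4-[(1S,2R,3S)-2-[(4-methoxybenzyl)oxy]-3-methyl-1,3-bis(triethylsilyloxy)pent-4-en-1-yl]-3-methylideneoxolan-2-one
Product: 22 (4R,5R)-5-[(1Z)-3-(tert-butyldiphenylsilyloxy)-2-methylprop-1-en-1-yl]-4-[(1S,2R,3S)-1,3-dihydroxy-2-[(4-methoxybenzyl)oxy]-3-methylpent-4-en-1-yl]-3-methylideneoxolan-2-one
Conditions: HF·pyridine, pyridine, THF, 0 °C → rt
Reagents that add atoms: none
Why: Buffered fluoride desilylation removes the two triethylsilyl ethers, which are far more labile than the tert-butyldiphenylsilyl ether, under non-ionising conditions that spare the tertiary allylic C10 oxygen.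

Step 15
Reactants: 22 (4R,5R)-5-[(1Z)-3-(tert-butyldiphenylsilyloxy)-2-methylprop-1-en-1-yl]-4-[(1S,2R,3S)-1,3-dihydroxy-2-[(4-methoxybenzyl)oxy]-3-methylpent-4-en-1-yl]-3-methylideneoxolan-2-one
Product: 23 (1S,2R,3S)-1-{(2R,3S)-2-[(1Z)-3-(tert-butyldiphenylsilyloxy)-2-methylprop-1-en-1-yl]-4-methylidene-5-oxooxolan-3-yl}-3-hydroxy-2-[(4-methoxybenzyl)oxy]-3-methylpent-4-en-1-yl 3-methylbutanoate
Conditions: (i-PrCH2CO)2O, DMAP (cat.), pyridine, CH2Cl2, 0 °C → rt
Reagents that add atoms: 3-methylbutanoic anhydride, CC(C)CC(=O)OC(=O)CC(C)C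
Why: DMAP-catalysed acylation takes the secondary C8 hydroxyl and leaves the tertiary C10 hydroxyl, so the isovalerate is placed at C8 while O9 is still blocked.

Step 16
Reactants: 23 the C8 isovalerate with C3–OTBDPS
Product: 24 (1S,2R,3S)-3-hydroxy-1-{(2R,3S)-2-[(1Z)-3-hydroxy-2-methylprop-1-en-1-yl]-4-methylidene-5-oxooxolan-3-yl}-2-[(4-methoxybenzyl)oxy]-3-methylpent-4-en-1-yl 3-methylbutanoate
Conditions: Bu4NF, AcOH, THF, 0 °C → rt
Reagents that add atoms: none
Why: Acetic-acid-buffered fluoride desilylation frees the C3 allylic alcohol without exposing the methylene lactone or the ester to base.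

Step 17
Reactants: 24 the C3 allylic alcohol
Product: 25 (1S,2R,3S)-3-hydroxy-2-[(4-methoxybenzyl)oxy]-3-methyl-1-{(2R,3S)-4-methylidene-2-[(1Z)-2-methyl-3-oxoprop-1-en-1-yl]-5-oxooxolan-3-yl}pent-4-en-1-yl 3-methylbutanoate
Conditions: MnO2, CH2Cl2, rt, dark
Reagents that add atoms: none
Why: Manganese dioxide oxidation is selective for the primary allylic alcohol (the tertiary allylic C10 hydroxyl cannot react) and mild enough to keep the Z enal.

Step 18
Reactants: 25 the C3 enal
Product: 27 (1S,2R,3S)-1-{(2R,3S,4R)-4-[(dimethylamino)methyl]-2-[(1Z)-3-(hydroxyimino)-2-methylprop-1-en-1-yl]-5-oxooxolan-3-yl}-3-hydroxy-2-[(4-methoxybenzyl)oxy]-3-methylpent-4-en-1-yl 3-methylbutanoate, via oxime 26 (not isolated)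
Conditions: NH2OH·HCl (1.1 equiv), NaOAc, EtOH, 0 °C; then Me2NH (2 M in THF), 0 °C → rt
Reagents that add atoms: hydroxylamine hydrochloride, NO.Cl; dimethylamine, CNC
Why: Oxime condensation with near-stoichiometric hydroxylamine outruns aza-Michael addition, and the following conjugate (aza-Michael) addition of dimethylamine masks the methylene lactone only after the electrophilic enal is gone; C11 is set by protonation and is erased in step 23.

Step 19
Reactants: 27 the open-chain C3 oxime with amine-masked lactone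
Product: 30 isoxazoline-bridged amine-masked germacranolide (1R,6R,7S,8S,9R,10R,11R), via hydroximoyl chloride 28 (not isolated), via nitrile oxide 29 (not isolated)
Conditions: HCl (1.0 equiv, Et2O), DMF, 0 °C; NCS (1.05 equiv), 0 °C → rt; then syringe-pump addition over 12 h into Et3N, CH2Cl2, 35 °C (final 1 mM)
Reagents that add atoms: none
Why: N-Chlorosuccinimide chlorinates the C3 aldoxime while the amine is held as its ammonium chloride, and slow release with Et3N gives the conjugated nitrile oxide 29, which adds to the C1=C2 vinyl group in a concerted (3+2) cycloaddition with C3 bonding to the terminal C2 and the dipole oxygen to C1. The closest known reaction type is the intramolecular nitrile oxide–alkene cycloaddition used to close medium and large carbocycles as bridged isoxazolines. The 4,5-dihydroisoxazole closes by the cycloaddition itself, and the ten-membered carbocycle closes with it in the bridged mode, because the tether C4–C10 joins the dipole carbon to the substituted alkene carbon. The one new stereocentre, C1, is controlled by the adjacent C10 quaternary carbinol (hydroxyl hydrogen-bonded to the incoming dipole oxygen) and by the tether, and either epimer serves because C1 becomes a ketone. The step needs intramolecular reaction at the vinyl group with carbon-to-C2 regiochemistry in preference to furoxan dimerisation: millimolar concentration with slow generation suppresses dimerisation, a monosubstituted alkene is biased towards carbon attack at its unsubstituted end, the fused alternative would need a nine-membered ring, the methylene lactone is masked, and the trans-lactone and the (Z)-C4=C5 alkene turn the two chain ends towards each other.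

Step 20
Reactants: 30 isoxazoline-bridged amine-masked germacranolide
Product: 32 (1R,6R,7S,8S,9R,10S,11R)-13-(dimethylamino)-1,10-dihydroxy-9-[(4-methoxybenzyl)oxy]-8-(3-methylbutanoyloxy)-3-oxo-11,13-dihydrogermacr-4(Z)-en-6,12-olide, via hydroxy imine 31 (not isolated)
Conditions: Mo(CO)6, MeCN/H2O (10:1), 80 °C
Reagents that add atoms: water, O
Why: Molybdenum hexacarbonyl-mediated reductive N–O cleavage of the isoxazoline gives the β-hydroxy imine, which water hydrolyses to the β-hydroxy ketone without the alkene reduction that hydrogenolysis would risk.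

Step 21
Reactants: 32 the C1-hydroxy C3-ketone
Product: 33 (6R,7S,8S,9R,10R,11R)-13-(dimethylamino)-10-hydroxy-9-[(4-methoxybenzyl)oxy]-8-(3-methylbutanoyloxy)-1,3-dioxo-11,13-dihydrogermacr-4(Z)-en-6,12-olide
Conditions: Dess–Martin periodinane, NaHCO3, CH2Cl2, 0 °C → rt
Reagents that add atoms: none
Why: Dess–Martin oxidation of the C1 carbinol gives the 1,3-diketone under neutral conditions that avoid retro-aldol cleavage and dehydration, and removes the C1 stereocentre.

Step 22
Reactants: 33 the α'-hydroxy 1,3-diketone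
Product: 36 (6R,7S,8S,9R,10R,11R)-13-(dimethylamino)-11,13-dihydrolobatin B, via hemiketal 34 (not isolated), via furanone PMB ether 35 (not isolated)
Conditions: TFA/CH2Cl2 (1:9), anisole, 0 °C; then TFA/CH2Cl2 (1:3), rt; aq. NaHCO3 work-up
Reagents that add atoms: none
Why: Acid-catalysed cyclodehydration of the α'-hydroxy-1,3-diketone, in which the free C10 hydroxyl adds to the C3 carbonyl and the hemiketal loses water to the 3(2H)-furanone while O9 is still blocked and cannot form a pyranone, is followed in the same flask by SN1 cleavage of the PMB ether with anisole as cation scavenger.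

Step 23
Reactants: 36 13-(dimethylamino)-11,13-dihydrolobatin B
Product: 38 lobatin B, via ammonium iodide 37 (not isolated)
Conditions: MeI, THF, rt; then aq. NaHCO3, CH2Cl2, rt
Reagents that add atoms: none
Why: Quaternisation of the tertiary amine and mild base-induced β-elimination of trimethylamine (Hofmann-type, E1cB) regenerates the C11=C13 methylene and removes the transient C11 stereocentre.

**Compound list**

1 | diethyl L-tartrate, diethyl (2R,3R)-2,3-dihydroxybutanedioate | CCOC(=O)[C@H](O)[C@@H](O)C(=O)OCC | starting material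
2 | diethyl (4R,5R)-2,2-dibutyl-1,3,2-dioxastannolane-4,5-dicarboxylate (stannylene acetal) | CCOC(=O)[C@@H]1O[Sn](CCCC)(CCCC)O[C@H]1C(=O)OCC | intermediate (not isolated)
3 | diethyl (2R,3R)-2-hydroxy-3-[(4-methoxybenzyl)oxy]butanedioate | CCOC(=O)[C@H](OCc1ccc(OC)cc1)[C@@H](O)C(=O)OCC | intermediate
4 | ethyl (2R,3S)-3,4-dihydroxy-2-[(4-methoxybenzyl)oxy]butanoate | CCOC(=O)[C@H](OCc1ccc(OC)cc1)[C@@H](O)CO | intermediate
5 | ethyl (2R,3S)-2-[(4-methoxybenzyl)oxy]-3,4-bis(triethylsilyloxy)butanoate | CCOC(=O)[C@H](OCc1ccc(OC)cc1)[C@@H](O[Si](CC)(CC)CC)CO[Si](CC)(CC)CC | intermediate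
6 | (2R,3S)-N-methoxy-2-[(4-methoxybenzyl)oxy]-N-methyl-3,4-bis(triethylsilyloxy)butanamide (Weinreb amide) | CON(C)C(=O)[C@H](OCc1ccc(OC)cc1)[C@@H](O[Si](CC)(CC)CC)CO[Si](CC)(CC)CC | intermediate (not isolated)
7 | (4R,5S)-4-[(4-methoxybenzyl)oxy]-5,6-bis(triethylsilyloxy)hex-1-en-3-one | C=CC(=O)[C@H](OCc1ccc(OC)cc1)[C@@H](O[Si](CC)(CC)CC)CO[Si](CC)(CC)CC | intermediate
8 | (3S,4R,5S)-4-[(4-methoxybenzyl)oxy]-3-methyl-5,6-bis(triethylsilyloxy)hex-1-en-3-ol | C=C[C@](C)(O)[C@H](OCc1ccc(OC)cc1)[C@@H](O[Si](CC)(CC)CC)CO[Si](CC)(CC)CC | intermediate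
9 | (3S,4R,5S)-4-[(4-methoxybenzyl)oxy]-3-methyl-3,5,6-tris(triethylsilyloxy)hex-1-ene | C=C[C@](C)(O[Si](CC)(CC)CC)[C@H](OCc1ccc(OC)cc1)[C@@H](O[Si](CC)(CC)CC)CO[Si](CC)(CC)CC | intermediate
10 | (2R,3R,4S)-3-[(4-methoxybenzyl)oxy]-4-methyl-2,4-bis(triethylsilyloxy)hex-5-enal (C7 aldehyde) | C=C[C@](C)(O[Si](CC)(CC)CC)[C@H](OCc1ccc(OC)cc1)[C@@H](O[Si](CC)(CC)CC)C=O | intermediate
11 | (3S,4R,5S)-4-[(4-methoxybenzyl)oxy]-3-methyl-3,5-bis(triethylsilyloxy)hept-1-en-6-yne | C=C[C@](C)(O[Si](CC)(CC)CC)[C@H](OCc1ccc(OC)cc1)[C@@H](O[Si](CC)(CC)CC)C#C | intermediate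
12 | lithium acetylide of 11 | C=C[C@](C)(O[Si](CC)(CC)CC)[C@H](OCc1ccc(OC)cc1)[C@@H](O[Si](CC)(CC)CC)C#C[Li] | intermediate (not isolated)
13 | methyl (4S,5R,6S)-5-[(4-methoxybenzyl)oxy]-6-methyl-4,6-bis(triethylsilyloxy)oct-7-en-2-ynoate | C=C[C@](C)(O[Si](CC)(CC)CC)[C@H](OCc1ccc(OC)cc1)[C@@H](O[Si](CC)(CC)CC)C#CC(=O)OC | intermediate
14 | methyl (4S,5R,6S)-2-(diisobutylalumanyl)-5-[(4-methoxybenzyl)oxy]-6-methyl-4,6-bis(triethylsilyloxy)octa-2,7-dienoate, C8 cis to the ester (vinylalane) | C=C[C@](C)(O[Si](CC)(CC)CC)[C@H](OCc1ccc(OC)cc1)[C@@H](O[Si](CC)(CC)CC)/C=C(/[Al](CC(C)C)CC(C)C)C(=O)OC | intermediate (not isolated)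
15 | methyl (2Z,4S,5R,6S)-5-[(4-methoxybenzyl)oxy]-6-methyl-2-[(4,4,5,5-tetramethyl-1,3,2-dioxaborolan-2-yl)methyl]-4,6-bis(triethylsilyloxy)octa-2,7-dienoate (allylboronate, C8 cis to the ester) | C=C[C@](C)(O[Si](CC)(CC)CC)[C@H](OCc1ccc(OC)cc1)[C@@H](O[Si](CC)(CC)CC)/C=C(/CB1OC(C)(C)C(C)(C)O1)C(=O)OC | intermediate
16 | 4-methyl-2(5H)-furanone | CC1=CC(=O)OC1 | starting material
17 | (2Z)-4-hydroxy-N-methoxy-N,3-dimethylbut-2-enamide | CON(C)C(=O)/C=C(/C)CO | intermediate (not isolated)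
18 | (2Z)-4-(tert-butyldiphenylsilyloxy)-N-methoxy-N,3-dimethylbut-2-enamide | CON(C)C(=O)/C=C(/C)CO[Si](c1ccccc1)(c1ccccc1)C(C)(C)C | intermediate
19 | (2Z)-4-(tert-butyldiphenylsilyloxy)-3-methylbut-2-enal (C3–C6 enal) | O=C/C=C(/C)CO[Si](c1ccccc1)(c1ccccc1)C(C)(C)C | intermediate
20 | O6-pinacolboryl anti adduct of 15 and 19, methyl ester (6R,7S,8S,9R,10S) | C=C[C@](C)(O[Si](CC)(CC)CC)[C@H](OCc1ccc(OC)cc1)[C@@H](O[Si](CC)(CC)CC)[C@@H](C(=C)C(=O)OC)[C@H](OB1OC(C)(C)C(C)(C)O1)/C=C(/C)CO[Si](c1ccccc1)(c1ccccc1)C(C)(C)C | intermediate (not isolated)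
21 | (4S,5R)-5-[(1Z)-3-(tert-butyldiphenylsilyloxy)-2-methylprop-1-en-1-yl]-4-[(1S,2R,3S)-2-[(4-methoxybenzyl)oxy]-3-methyl-1,3-bis(triethylsilyloxy)pent-4-en-1-yl]-3-methylideneoxolan-2-one (trans-lactone) | C=C[C@](C)(O[Si](CC)(CC)CC)[C@H](OCc1ccc(OC)cc1)[C@@H](O[Si](CC)(CC)CC)[C@H]1C(=C)C(=O)O[C@@H]1/C=C(/C)CO[Si](c1ccccc1)(c1ccccc1)C(C)(C)C | intermediate
22 | (4R,5R)-5-[(1Z)-3-(tert-butyldiphenylsilyloxy)-2-methylprop-1-en-1-yl]-4-[(1S,2R,3S)-1,3-dihydroxy-2-[(4-methoxybenzyl)oxy]-3-methylpent-4-en-1-yl]-3-methylideneoxolan-2-one | C=C[C@](C)(O)[C@H](OCc1ccc(OC)cc1)[C@@H](O)[C@H]1C(=C)C(=O)O[C@@H]1/C=C(/C)CO[Si](c1ccccc1)(c1ccccc1)C(C)(C)C | intermediate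
23 | (1S,2R,3S)-1-{(2R,3S)-2-[(1Z)-3-(tert-butyldiphenylsilyloxy)-2-methylprop-1-en-1-yl]-4-methylidene-5-oxooxolan-3-yl}-3-hydroxy-2-[(4-methoxybenzyl)oxy]-3-methylpent-4-en-1-yl 3-methylbutanoate | C=C[C@](C)(O)[C@H](OCc1ccc(OC)cc1)[C@@H](OC(=O)CC(C)C)[C@H]1C(=C)C(=O)O[C@@H]1/C=C(/C)CO[Si](c1ccccc1)(c1ccccc1)C(C)(C)C | intermediate
24 | (1S,2R,3S)-3-hydroxy-1-{(2R,3S)-2-[(1Z)-3-hydroxy-2-methylprop-1-en-1-yl]-4-methylidene-5-oxooxolan-3-yl}-2-[(4-methoxybenzyl)oxy]-3-methylpent-4-en-1-yl 3-methylbutanoate | C=C[C@](C)(O)[C@H](OCc1ccc(OC)cc1)[C@@H](OC(=O)CC(C)C)[C@H]1C(=C)C(=O)O[C@@H]1/C=C(/C)CO | intermediate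
25 | (1S,2R,3S)-3-hydroxy-2-[(4-methoxybenzyl)oxy]-3-methyl-1-{(2R,3S)-4-methylidene-2-[(1Z)-2-methyl-3-oxoprop-1-en-1-yl]-5-oxooxolan-3-yl}pent-4-en-1-yl 3-methylbutanoate | C=C[C@](C)(O)[C@H](OCc1ccc(OC)cc1)[C@@H](OC(=O)CC(C)C)[C@H]1C(=C)C(=O)O[C@@H]1/C=C(/C)C=O | intermediate
26 | C3 aldoxime of 25 (methylene lactone still free; oxime geometry not defined) | C=C[C@](C)(O)[C@H](OCc1ccc(OC)cc1)[C@@H](OC(=O)CC(C)C)[C@H]1C(=C)C(=O)O[C@@H]1/C=C(/C)C=NO | intermediate (not isolated)
27 | (1S,2R,3S)-1-{(2R,3S,4R)-4-[(dimethylamino)methyl]-2-[(1Z)-3-(hydroxyimino)-2-methylprop-1-en-1-yl]-5-oxooxolan-3-yl}-3-hydroxy-2-[(4-methoxybenzyl)oxy]-3-methylpent-4-en-1-yl 3-methylbutanoate (key-step precursor) | C=C[C@](C)(O)[C@H](OCc1ccc(OC)cc1)[C@@H](OC(=O)CC(C)C)[C@H]1[C@H](CN(C)C)C(=O)O[C@@H]1/C=C(/C)C=NO | intermediate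
28 | C3 hydroximoyl chloride of 27 (formed as its ammonium chloride; drawn as free base) | C=C[C@](C)(O)[C@H](OCc1ccc(OC)cc1)[C@@H](OC(=O)CC(C)C)[C@H]1[C@H](CN(C)C)C(=O)O[C@@H]1/C=C(/C)C(Cl)=NO | intermediate (not isolated)
29 | C3 nitrile oxide | C=C[C@](C)(O)[C@H](OCc1ccc(OC)cc1)[C@@H](OC(=O)CC(C)C)[C@H]1[C@H](CN(C)C)C(=O)O[C@@H]1/C=C(/C)C#[N+][O-] | intermediate (not isolated)
30 | isoxazoline-bridged germacranolide: (1R,6R,7S,8S,9R,10R,11R)-13-(dimethylamino)-10-hydroxy-9-[(4-methoxybenzyl)oxy]-8-(3-methylbutanoyloxy)-11,13-dihydrogermacr-4(Z)-en-6,12-olide in which C3=N–O–C1 and C1–C2–C3 form a 4,5-dihydroisoxazole (key-step product) | CN(C)C[C@@H]1C(=O)O[C@@H]2/C=C(/C)C3=NO[C@H](C3)[C@](C)(O)[C@H](OCc4ccc(OC)cc4)[C@@H](OC(=O)CC(C)C)[C@@H]12 | intermediate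
31 | C3 imine, C1 alcohol from N–O cleavage of 30 | CN(C)C[C@@H]1C(=O)O[C@@H]2/C=C(/C)C(=N)C[C@@H](O)[C@](C)(O)[C@H](OCc3ccc(OC)cc3)[C@@H](OC(=O)CC(C)C)[C@@H]12 | intermediate (not isolated)
32 | (1R,6R,7S,8S,9R,10S,11R)-13-(dimethylamino)-1,10-dihydroxy-9-[(4-methoxybenzyl)oxy]-8-(3-methylbutanoyloxy)-3-oxo-11,13-dihydrogermacr-4(Z)-en-6,12-olide | CN(C)C[C@@H]1C(=O)O[C@@H]2/C=C(/C)C(=O)C[C@@H](O)[C@](C)(O)[C@H](OCc3ccc(OC)cc3)[C@@H](OC(=O)CC(C)C)[C@@H]12 | intermediate
33 | (6R,7S,8S,9R,10R,11R)-13-(dimethylamino)-10-hydroxy-9-[(4-methoxybenzyl)oxy]-8-(3-methylbutanoyloxy)-1,3-dioxo-11,13-dihydrogermacr-4(Z)-en-6,12-olide | CN(C)C[C@@H]1C(=O)O[C@@H]2/C=C(/C)C(=O)CC(=O)[C@](C)(O)[C@H](OCc3ccc(OC)cc3)[C@@H](OC(=O)CC(C)C)[C@@H]12 | intermediate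
34 | cyclic hemiketal of 33 (O10 bonded to C3; C3 configuration not defined) | CN(C)C[C@@H]1C(=O)O[C@@H]2/C=C(/C)C3(O)CC(=O)[C@](C)(O3)[C@H](OCc4ccc(OC)cc4)[C@@H](OC(=O)CC(C)C)[C@@H]12 | intermediate (not isolated)
35 | 9-O-(4-methoxybenzyl)-13-(dimethylamino)-11,13-dihydrolobatin B | CN(C)C[C@@H]1C(=O)O[C@@H]2/C=C(/C)C3=CC(=O)[C@](C)(O3)[C@H](OCc4ccc(OC)cc4)[C@@H](OC(=O)CC(C)C)[C@@H]12 | intermediate (not isolated)
36 | (6R,7S,8S,9R,10R,11R)-13-(dimethylamino)-11,13-dihydrolobatin B | CN(C)C[C@@H]1C(=O)O[C@@H]2/C=C(/C)C3=CC(=O)[C@](C)(O3)[C@H](O)[C@@H](OC(=O)CC(C)C)[C@@H]12 | intermediate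
37 | 13-(trimethylammonio)-11,13-dihydrolobatin B iodide | C[N+](C)(C)C[C@@H]1C(=O)O[C@@H]2/C=C(/C)C3=CC(=O)[C@](C)(O3)[C@H](O)[C@@H](OC(=O)CC(C)C)[C@@H]12.[I-] | intermediate (not isolated)
38 | lobatin B (4Z,6R,7S,8S,9R,10R) | C=C1C(=O)O[C@@H]2/C=C(/C)C3=CC(=O)[C@](C)(O3)[C@H](O)[C@@H](OC(=O)CC(C)C)[C@@H]12 | target

**Step count.** Total: 23 steps. Longest linear sequence: 21 steps (steps 1–10 and 13–23, from diethyl L-tartrate).

**Steps most likely to fail**

1. Step 19. The conjugated nitrile oxide may dimerise to the furoxan or oligomerise faster than the entropically and transannularly costly ten-membered closure. The fallback exchanges the two ring-forming events: the isoxazoline is made intermolecularly and the ring is closed at C6–C7. It sets out from allylboronate 15 and returns at 30. Commercial 3-methyl-2(5H)-furanone (CC1=CCOC1=O) is reduced with i-Bu2AlH (CH2Cl2, −78 °C) to the lactol 3-methyl-2,5-dihydrofuran-2-ol F1, which NH2OH·HCl/NaOAc opens to (2Z)-4-hydroxy-2-methylbut-2-enal oxime F2. Chlorination of F2 (NCS, DMF) and slow addition of Et3N in the presence of 15 gives, with the normal intermolecular regiochemistry, the 5-substituted isoxazoline allylboronate F3. MnO2 oxidises its C6 allylic alcohol to the enal F4, which on warming in dilute toluene undergoes intramolecular allylboration and lactonisation to the isoxazoline-bridged methylene lactone bis(triethylsilyl) ether F5. HF·pyridine frees the C8 and C10 hydroxyls to give the diol F6, isovaleric anhydride/DMAP acylates C8 to give the isovalerate F7, and Me2NH addition to the methylene lactone gives 30 (its C1 epimer, if formed, converges at 33).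

2. Step 13. The hindered, electron-poor allylboronate may add to the enal too slowly, so that Z/E isomerisation of the enal or protodeboronation competes. The fallback uses a more nucleophilic allylindium reagent and corrects its syn selectivity afterwards; it sets out from aldehyde 10 and returns at 21. Morita–Baylis–Hillman reaction of 10 with methyl acrylate (DABCO) gives the Baylis–Hillman alcohol F8, and NBS/Me2S converts it with allylic transposition into the (Z)-2-(bromomethyl)enoate F9. Indium metal in THF/H2O couples F9 with enal 19 in a Barbier reaction to give the syn homoallylic alcohol F10 (C6 epimer of the required adduct). LiOH saponifies the methyl ester to the hydroxy acid F11, and Mitsunobu lactonisation (PPh3, DIAD) closes the lactone with inversion at C6 to give 21.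

3. Step 10. The alkene geometry may be lost through equilibration of the aluminium allenolate, or the alkylation with the iodomethylboronate may be sluggish. The fallback fixes the geometry in a configurationally stable vinyl halide; it sets out from alkynoate 13 and returns at 15. Syn-hydrostannation with Bu3SnH and the zerovalent palladium catalyst Pd(PPh3)4 gives the α-stannyl enoate F12 (tin at C11, C8 cis to the ester). Iododestannylation with I2 gives the α-iodo enoate F13 with retention. Negishi coupling of F13 with (pinacolboryl)methylzinc iodide (from ICH2B(pin) and Zn) under Pd(PPh3)4 gives 15.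

**Further compounds**

F1 | step 19 | 3-methyl-2,5-dihydrofuran-2-ol (racemic lactol) | CC1=CCOC1O
F2 | step 19 | (2Z)-4-hydroxy-2-methylbut-2-enal oxime | OC/C=C(/C)C=NO
F3 | step 19 | intermolecular cycloadduct of 15: 5-substituted 4,5-dihydroisoxazole carrying the (Z)-C4=C5–C6H2OH chain on C3 (C1 configuration not defined) | OC/C=C(/C)C1=NOC(C1)[C@](C)(O[Si](CC)(CC)CC)[C@H](OCc1ccc(OC)cc1)[C@@H](O[Si](CC)(CC)CC)/C=C(/CB1OC(C)(C)C(C)(C)O1)C(=O)OC
F4 | step 19 | C6 aldehyde of F3 | O=C/C=C(/C)C1=NOC(C1)[C@](C)(O[Si](CC)(CC)CC)[C@H](OCc1ccc(OC)cc1)[C@@H](O[Si](CC)(CC)CC)/C=C(/CB1OC(C)(C)C(C)(C)O1)C(=O)OC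
F5 | step 19 | isoxazoline-bridged α-methylene germacranolide, 8,10-bis(triethylsilyl) ether, 9-PMB ether | C=C1C(=O)O[C@@H]2/C=C(/C)C3=NOC(C3)[C@](C)(O[Si](CC)(CC)CC)[C@H](OCc4ccc(OC)cc4)[C@@H](O[Si](CC)(CC)CC)[C@@H]12
F6 | step 19 | 8,10-diol of F5 | C=C1C(=O)O[C@@H]2/C=C(/C)C3=NOC(C3)[C@](C)(O)[C@H](OCc4ccc(OC)cc4)[C@@H](O)[C@@H]12
F7 | step 19 | 8-O-isovalerate of F6 | C=C1C(=O)O[C@@H]2/C=C(/C)C3=NOC(C3)[C@](C)(O)[C@H](OCc4ccc(OC)cc4)[C@@H](OC(=O)CC(C)C)[C@@H]12
F8 | step 13 | methyl 2-[(2S,3R,4S)-1-hydroxy-3-[(4-methoxybenzyl)oxy]-4-methyl-2,4-bis(triethylsilyloxy)hex-5-en-1-yl]prop-2-enoate (C7 epimers) | C=C[C@](C)(O[Si](CC)(CC)CC)[C@H](OCc1ccc(OC)cc1)[C@@H](O[Si](CC)(CC)CC)C(O)C(=C)C(=O)OC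
F9 | step 13 | methyl (2Z,4S,5R,6S)-2-(bromomethyl)-5-[(4-methoxybenzyl)oxy]-6-methyl-4,6-bis(triethylsilyloxy)octa-2,7-dienoate | C=C[C@](C)(O[Si](CC)(CC)CC)[C@H](OCc1ccc(OC)cc1)[C@@H](O[Si](CC)(CC)CC)/C=C(\CBr)C(=O)OC
F10 | step 13 | syn homoallylic alcohol methyl ester (C6 epimer of the free alcohol of 20) | C=C[C@](C)(O[Si](CC)(CC)CC)[C@H](OCc1ccc(OC)cc1)[C@@H](O[Si](CC)(CC)CC)[C@@H](C(=C)C(=O)OC)[C@@H](O)/C=C(/C)CO[Si](c1ccccc1)(c1ccccc1)C(C)(C)C
F11 | step 13 | carboxylic acid of F10 | C=C[C@](C)(O[Si](CC)(CC)CC)[C@H](OCc1ccc(OC)cc1)[C@@H](O[Si](CC)(CC)CC)[C@@H](C(=C)C(=O)O)[C@@H](O)/C=C(/C)CO[Si](c1ccccc1)(c1ccccc1)C(C)(C)C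
F12 | step 10 | methyl (2E,4S,5R,6S)-5-[(4-methoxybenzyl)oxy]-6-methyl-2-(tributylstannyl)-4,6-bis(triethylsilyloxy)octa-2,7-dienoate | C=C[C@](C)(O[Si](CC)(CC)CC)[C@H](OCc1ccc(OC)cc1)[C@@H](O[Si](CC)(CC)CC)/C=C(/[Sn](CCCC)(CCCC)CCCC)C(=O)OC
F13 | step 10 | methyl (2E,4S,5R,6S)-2-iodo-5-[(4-methoxybenzyl)oxy]-6-methyl-4,6-bis(triethylsilyloxy)octa-2,7-dienoate | C=C[C@](C)(O[Si](CC)(CC)CC)[C@H](OCc1ccc(OC)cc1)[C@@H](O[Si](CC)(CC)CC)/C=C(/I)C(=O)OC
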